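**Plan**
1. Retrosynthesis: the C15 ketone/C16 methylene, the two acetates and the C12 alcohol are late adjustments. Ring C is cut at C13–C14 and C9–C11, ring B at C9–C10 and C5–C6.
2. Enabling feature: C11 and C13 are the two α-carbons of a five-membered ketone whose carbonyl carbon is the one-carbon bridge C12. C9–C8–C14 is the β-carbon, α-carbon and α-CH2Br of a ring B enone with a temporary C7 carbonyl, so one bis-nucleophile and one bis-electrophile close the bicyclo[3.2.1]octan-8-one in one operation.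
3. Forward: ring A (2,6,6-trimethylcyclohexenone) gains ring B by Mukaiyama–Michael/aldol annulation and is taken to the 8-(bromomethyl)-8-en-7-one 16. Meso ketone 20 comes from cyclopent-3-en-1-ol, and alkylation/Michael annulation of the two closes ring C (25).
4. Endgame: C8=C9 by Saegusa–Ito oxidation, transposition of the C7 oxygen to C6 through an enol triflate, reduction at C6 and C12, conversion of the 15,16-diol into the 15-oxo-16-methylene unit, acetylation.
5. Stereochemistry: C1 from asymmetric conjugate borylation; C10 and C5 by substrate control; C11/C13 from chiral lithium amide desymmetrisation of 20 with bonding on the convex face; C6 and C12 from hydride addition to ketones on their open faces.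

Key step: step 13

Assumption: the (R,R)-amide in step 13 is taken to remove the α-proton on the carbon that becomes C13, and the (R,R)-ligand in step 1 to give the 3S alcohol; if either sense proves opposite, the enantiomeric amine or ligand is used.
Convention: locants are those of the target; α is the face of rings A/B that carries the C10 methyl, β the other face.

**Route**

Step 1
Reactants: 1 2,6,6-trimethylcyclohex-2-en-1-one
Product: 3 (3S)-3-hydroxy-2,6,6-trimethylcyclohexan-1-one (C2 epimers), via pinacol boronate 2 (not isolated)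
Conditions: B2pin2, CuCl (cat.), NaOtBu (cat.), (R,R)-2,3-bis(tert-butylmethylphosphino)quinoxaline (cat.), MeOH, THF, rt; then 30% H2O2, aq. NaHCO3, 0 °C
Reagents that add atoms: bis(pinacolato)diboron CC1(C)OB(OC1(C)C)B2OC(C)(C)C(C)(C)O2 (boron of 2); hydrogen peroxide OO
Why: Copper-catalysed asymmetric conjugate borylation followed by stereoretentive C–B oxidation should set C1 under ligand control, and the epimeric methyl-bearing carbon becomes trigonal in step 2.

Step 2
Reactants: 3 (3S)-3-hydroxy-2,6,6-trimethylcyclohexan-1-one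
Product: 4 (3S)-1,3-bis(tert-butyldimethylsilyloxy)-2,6,6-trimethylcyclohex-1-ene
Conditions: TBSOTf (2.4 equiv), Et3N, CH2Cl2, 0 °C
Reagents that add atoms: tert-butyldimethylsilyl triflate CC(C)(C)[Si](C)(C)OS(=O)(=O)C(F)(F)F
Why: O-silylation and soft enolisation with a silyl triflate should give a single silyl enol ether, because the ketone has only one enolisable α-carbon (the future C10) and no free enolate next to the β-oxygen is formed.

Step 3
Reactants: 4 (3S)-1,3-bis(tert-butyldimethylsilyloxy)-2,6,6-trimethylcyclohex-1-ene; 5 but-3-en-2-one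
Product: 6 (2R,3S)-3-(tert-butyldimethylsilyloxy)-2,6,6-trimethyl-2-(3-oxobutyl)cyclohexan-1-one
Conditions: TiCl4, CH2Cl2, −78 °C; H2O
Reagents that add atoms: none
Why: Mukaiyama–Michael addition in which the enone approaches the silyl enol ether anti to the neighbouring pseudo-axial silyloxy group, which should set quaternary C10 with its methyl cis to the C1 oxygen.

Step 4
Reactants: 6 (2R,3S)-3-(tert-butyldimethylsilyloxy)-2,6,6-trimethyl-2-(3-oxobutyl)cyclohexan-1-one
Product: 7 (4aS,5S)-5-(tert-butyldimethylsilyloxy)-4a,8,8-trimethyl-4,4a,5,6,7,8-hexahydronaphthalen-2(3H)-one (ring A/B 5-en-7-one with 1α-OTBS)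
Conditions: KOH, xylenes, 110 °C (Dean–Stark)
Reagents that add atoms: none
Why: Intramolecular aldol condensation (second half of a Robinson annulation) in which only the methyl ketone can enolise productively, the quaternary C10 excluding retro-Michael cleavage and β-elimination of the silyloxy group.

Step 5
Reactants: 7 ring A/B 5-en-7-one
Product: 9 1α-(tert-butyldimethylsilyloxy)-7-(triethylsilyloxy)-4,4,10-trimethyl-trans-decal-6-ene (5β-H), via lithium enolate 8 (not isolated)
Conditions: Li, NH3 (l), t-BuOH (1 equiv), THF, −78 °C; evaporate NH3; then Et3SiCl, Et3N, THF, −78 to 0 °C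
Reagents that add atoms: chlorotriethylsilane CC[Si](CC)(CC)Cl
Why: Dissolving-metal (Birch-type) enone reduction with axial protonation at C5 should give the trans ring fusion, and silylation fixes the regiodefined C6=C7 enolate.

Step 6
Reactants: 9 trans-decalin 7-silyl enol ether
Product: 11 1α-(tert-butyldimethylsilyloxy)-6β-(triethylsilyloxy)-4,4,10-trimethyl-trans-decalin-7-one, via silyloxy epoxide 10 (not isolated)
Conditions: mCPBA, NaHCO3, CH2Cl2, −20 to 0 °C
Reagents that add atoms: meta-chloroperoxybenzoic acid OOC(=O)c1cccc(Cl)c1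
Why: Rubottom oxidation in which epoxidation occurs on the β-face away from the axial C4 and C10 methyls and a 1,4-silyl shift delivers the α-silyloxy ketone (the C6 centre is made trigonal again in step 17).

Step 7
Reactants: 11 6β-silyloxy-7-ketone
Product: 13 1α-(tert-butyldimethylsilyloxy)-6β-(triethylsilyloxy)-4,4,10-trimethyl-trans-decal-8-en-7-one, via lithium enolate 12 (not isolated)
Conditions: LiN(iPr)2, THF, −78 °C; then PhS(Cl)=NtBu, −78 °C
Reagents that add atoms: none
Why: Kinetic deprotonation at the C8 methylene (C6 is tertiary and shielded) followed by sulfinimidoyl chloride dehydrogenation (Mukaiyama dehydrogenation, syn-elimination of the α-sulfilimine) should give the C8=C9 enone.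

Step 8
Reactants: 13 8-en-7-one; 14 formaldehyde
Product: 15 8-(hydroxymethyl)-1α-(tert-butyldimethylsilyloxy)-6β-(triethylsilyloxy)-4,4,10-trimethyl-trans-decal-8-en-7-one
Conditions: 37% aq. HCHO, DMAP, THF, rt
Reagents that add atoms: none
Why: Morita–Baylis–Hillman hydroxymethylation, the amine adding reversibly to C9 and the resulting enolate capturing formaldehyde at C8.

Step 9
Reactants: 15 8-(hydroxymethyl) enone
Product: 16 8-(bromomethyl)-1α-(tert-butyldimethylsilyloxy)-6β-(triethylsilyloxy)-4,4,10-trimethyl-trans-decal-8-en-7-one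
Conditions: CBr4, PPh3, CH2Cl2, 0 °C
Reagents that add atoms: carbon tetrabromide BrC(Br)(Br)Br
Why: Appel bromination of the primary allylic alcohol under neutral conditions that leave both silyl ethers intact.

Step 10
Reactants: 17 cyclopent-3-en-1-ol
Product: 18 cyclopentane-1,2,4-triol (1,2-cis diol, 4-OH trans)
Conditions: OsO4 (cat.), N-methylmorpholine N-oxide, acetone/H2O, rt
Reagents that add atoms: N-methylmorpholine N-oxide C[N+]1([O-])CCOCC1; water O
Why: Catalytic syn-dihydroxylation (Upjohn conditions), expected mainly anti to the hydroxyl; the carbinol centre is erased in step 12, so its epimer converges.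

Step 11
Reactants: 18 cyclopentane-1,2,4-triol
Product: 19 cis-3,4-(isopropylidenedioxy)cyclopentan-1-ol
Conditions: 2,2-dimethoxypropane, TsOH (cat.), acetone, rt
Reagents that add atoms: 2,2-dimethoxypropane COC(C)(C)OC
Why: Acid-catalysed transketalisation, in which only the cis-1,2-diol can form the five-membered acetonide.

Step 12
Reactants: 19 cis-3,4-(isopropylidenedioxy)cyclopentan-1-ol
Product: 20 meso cis-3,4-(isopropylidenedioxy)cyclopentan-1-one
Conditions: Dess–Martin periodinane, CH2Cl2, rt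
Reagents that add atoms: none
Why: Dess–Martin oxidation under non-basic conditions, which avoid β-elimination of the dioxolane oxygen from the product ketone.

Step 13
Reactants: 20 meso cis-3,4-(isopropylidenedioxy)cyclopentan-1-one; 16 ring A/B 8-(bromomethyl)-8-en-7-one
Product: 25 tetracyclic 12-ketone 7-(triethylsilyl) enol ether (15,16-O-isopropylidene; 1α-OTBS; 6β-OTES; 9α-H), via lithium enolate 21 (not isolated), via monoalkylated ketone 22 (not isolated), via C11 lithium enolate 23 (not isolated), via tetracyclic C7 lithium enolate 24 (not isolated)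
Conditions: (R,R)-bis(1-phenylethyl)amine, n-BuLi, LiCl, THF, −78 °C, then 20; then 16, −78 °C; then LiN(SiMe3)2, −78 to −40 °C; then Et3SiCl, −78 °C to rt
Reagents that add atoms: chlorotriethylsilane CC[Si](CC)(CC)Cl
Why: The chiral lithium amide removes one of the two enantiotopic α-protons of 20, enolate 21 displaces the primary allylic bromide at C14 (SN2) on its convex face anti to the dioxolane (C13–C14), LiN(SiMe3)2 then enolises the remaining α-methylene C11, and this enolate adds to C9 of the tethered enone (intramolecular Michael addition, C9–C11), the C7 enolate 24 being silylated. The closest known reaction type is the α,α'-annulation of cyclic ketone enolates and enamines with 2-(halomethyl)acrylates and 2-(halomethyl)enones, which gives bridged bicyclic ketones in the same alkylation-then-Michael order. Ring C closes in a 6-endo-trig mode (both alkene carbons C8 and C9 lie in the new ring and the enolate is endocyclic to it), which is allowed for enolates. C13 is set by the amide's choice of α-carbon together with attack anti to the dioxolane, C11 must bond on the same convex face because the C9–C8–C14 bridge can only span the cyclopentanone cis, C9 is set by axial attack on the β-face anti to the axial C10 methyl through a chair that places the C15–C16 bridge under ring B, and C8 stays trigonal. The step needs selection of the α-carbon (secured by the amide), SN2 rather than SN2' alkylation (secured by the hindered C9 next to quaternary C10), and ring closure faster than β-elimination of the dioxolane oxygen (favoured by lithium counter-ions at or below −40 °C).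

Step 14
Reactants: 25 tetracyclic 12-ketone 7-silyl enol ether
Product: 26 tetracyclic 12-alcohol (OH syn to C15/C16)
Conditions: NaBH4, EtOH/THF, −20 °C
Reagents that add atoms: none
Why: Borohydride reduction of the strained bridging ketone from the face of the three-carbon bridge, the other face being closed by the exo dioxolane oxygens, which should set C12 as in the target.

Step 15
Reactants: 26 tetracyclic 12-alcohol
Product: 27 12-O-(4-methoxybenzyl) ether of 26
Conditions: NaH, 4-methoxybenzyl chloride, Bu4NI (cat.), THF/DMF, 0 °C to rt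
Reagents that add atoms: 4-methoxybenzyl chloride COc1ccc(CCl)cc1
Why: Williamson etherification under basic conditions that the silyl enol ether, silyl ethers and acetonide tolerate.

Step 16
Reactants: 27 12-O-PMB silyl enol ether
Product: 28 12-O-PMB tetracyclic 8-en-7-one (15,16-O-isopropylidene; 1α-OTBS; 6β-OTES)
Conditions: Pd(OAc)2 (1.1 equiv), MeCN, 40 °C
Reagents that add atoms: none
Why: Saegusa–Ito oxidation, palladium binding C8 on the α-face away from the bicycle so that syn β-hydride elimination can use the α-hydrogen on C9 and give the tetrasubstituted endocyclic enone.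

Step 17
Reactants: 28 tetracyclic 8-en-7-one
Product: 30 6-(triethylsilyloxy)-6,8-dien-7-yl triflate, via potassium dienolate 29 (not isolated)
Conditions: KN(SiMe3)2, THF, −78 °C; then N-(5-chloropyridin-2-yl)bis(trifluoromethanesulfonimide), −78 to −20 °C
Reagents that add atoms: N-(5-chloropyridin-2-yl)bis(trifluoromethanesulfonimide) FC(F)(F)S(=O)(=O)N(c1ccc(Cl)cn1)S(=O)(=O)C(F)(F)F
Why: Enolate O-triflation, C6–H being the only enolisable position because the γ-hydrogen on C11 is at a bridgehead and C10 is quaternary.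

Step 18
Reactants: 30 dienyl triflate
Product: 31 6-(triethylsilyloxy)-6,8-diene (12-O-PMB; 15,16-O-isopropylidene; 1α-OTBS)
Conditions: Pd(OAc)2 (cat.), PPh3, Bu3N, HCO2H, DMF, 60 °C
Reagents that add atoms: none
Why: Palladium-catalysed formate reduction of an enol triflate replaces C7–O by C7–H and leaves the C6 silyl dienol ether, so the oxygen is transposed from C7 to C6.

Step 19
Reactants: 31 6-silyloxy-6,8-diene
Product: 33 8-en-6α-ol (12-O-PMB; 15,16-O-isopropylidene; 1α-OTBS), via 8-en-6-one 32 (not isolated)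
Conditions: Bu4NF, AcOH, THF, −78 to −20 °C; then NaBH4, MeOH, −40 °C
Reagents that add atoms: none
Why: Fluoride desilylation releases the dienolate, which is protonated kinetically at C7 to the β,γ-unsaturated ketone, and borohydride then attacks C6 from the β-face (the α-face is closed by the axial C4 and C10 methyls) to give the axial 6α-alcohol.

Step 20
Reactants: 33 8-en-6α-ol
Product: 34 8-ene-1α,6α-diol (12-O-PMB; 15,16-O-isopropylidene)
Conditions: HF·pyridine, pyridine, THF, 0 °C to rt
Reagents that add atoms: none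
Why: Buffered fluoride desilylation of the secondary silyl ether, which the acetonide and the benzyl-type ether tolerate.

Step 21
Reactants: 34 1α,6α-diol
Product: 35 1α,6α-diacetate (12-O-PMB; 15,16-O-isopropylidene)
Conditions: Ac2O, DMAP, pyridine, 60 °C
Reagents that add atoms: acetic anhydride CC(=O)OC(C)=O
Why: DMAP-catalysed acylation, forced by heat for the axial C6 hydroxyl, with C12 masked so that it stays free of acetate.

Step 22
Reactants: 35 1α,6α-diacetate acetonide
Product: 36 15,16-diol 1α,6α-diacetate (12-O-PMB)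
Conditions: AcOH/H2O (4:1), 45 °C
Reagents that add atoms: none
Why: Mild acid hydrolysis of the acetonide, under which acetates, the PMB ether and the tetrasubstituted alkene are stable.

Step 23
Reactants: 36 15,16-diol
Product: 37 15,16-dione 1α,6α-diacetate (12-O-PMB)
Conditions: IBX (3 equiv), DMSO, rt
Reagents that add atoms: none
Why: IBX oxidation of a vicinal diol to the 1,2-diketone without C–C cleavage, the bridgehead α-carbons excluding enolisation.

Step 24
Reactants: 37 15,16-dione
Product: 38 12-O-(4-methoxybenzyl)-1α,6α-diacetoxyjungermannenone C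
Conditions: Ph3PCH3Br, KN(SiMe3)2, THF, −78 °C; then 37 (1.0 equiv ylide), −78 to 0 °C
Reagents that add atoms: methyltriphenylphosphonium bromide C[P+](c1ccccc1)(c1ccccc1)c1ccccc1.[Br-]
Why: Wittig mono-methylenation of a 1,2-diketone at the less hindered C16 carbonyl, because the endo approach to C15 is closed by ring A and the C1 acetoxy group lying next to C11, and the enone formed is less electrophilic toward the ylide than the diketone.

Step 25
Reactants: 38 12-O-PMB ether
Product: 39 1α,6α-diacetoxyjungermannenone C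
Conditions: DDQ, CH2Cl2/pH 7 buffer, 0 °C to rt
Reagents that add atoms: none
Why: Oxidative cleavage of the 4-methoxybenzyl ether with DDQ under neutral conditions that spare the acetates and the α-methylene ketone.

**Compound list**
1 | 2,6,6-trimethylcyclohex-2-en-1-one | CC1=CCCC(C)(C)C1=O | starting material
2 | (3S)-2,6,6-trimethyl-3-(4,4,5,5-tetramethyl-1,3,2-dioxaborolan-2-yl)cyclohexan-1-one (C2 epimers) | CC1C(=O)C(C)(C)CC[C@@H]1B2OC(C)(C)C(C)(C)O2 | intermediate (not isolated)
3 | (3S)-3-hydroxy-2,6,6-trimethylcyclohexan-1-one (C2 epimers) | CC1C(=O)C(C)(C)CC[C@@H]1O | intermediate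
4 | (3S)-1,3-bis(tert-butyldimethylsilyloxy)-2,6,6-trimethylcyclohex-1-ene | CC1=C(O[Si](C)(C)C(C)(C)C)C(C)(C)CC[C@@H]1O[Si](C)(C)C(C)(C)C | intermediate
5 | but-3-en-2-one | CC(=O)C=C | starting material
6 | (2R,3S)-3-(tert-butyldimethylsilyloxy)-2,6,6-trimethyl-2-(3-oxobutyl)cyclohexan-1-one | CC(=O)CC[C@@]1(C)C(=O)C(C)(C)CC[C@@H]1O[Si](C)(C)C(C)(C)C | intermediate
7 | (4aS,5S)-5-(tert-butyldimethylsilyloxy)-4a,8,8-trimethyl-4,4a,5,6,7,8-hexahydronaphthalen-2(3H)-one | C[C@]12CCC(=O)C=C1C(C)(C)CC[C@@H]2O[Si](C)(C)C(C)(C)C | intermediate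
8 | lithium C6=C7 enolate of the trans-decalin-7-one (1α-OTBS, 5β-H) | C[C@]12CCC(O[Li])=C[C@@H]1C(C)(C)CC[C@@H]2O[Si](C)(C)C(C)(C)C | intermediate (not isolated)
9 | 1α-(tert-butyldimethylsilyloxy)-7-(triethylsilyloxy)-4,4,10-trimethyl-trans-decal-6-ene | C[C@]12CCC(O[Si](CC)(CC)CC)=C[C@@H]1C(C)(C)CC[C@@H]2O[Si](C)(C)C(C)(C)C | intermediate
10 | 6β,7β-epoxide of 9 | C[C@]12CC[C@@]3(O[Si](CC)(CC)CC)O[C@H]3[C@@H]1C(C)(C)CC[C@@H]2O[Si](C)(C)C(C)(C)C | intermediate (not isolated)
11 | 1α-(tert-butyldimethylsilyloxy)-6β-(triethylsilyloxy)-4,4,10-trimethyl-trans-decalin-7-one | C[C@]12CCC(=O)[C@@H](O[Si](CC)(CC)CC)[C@@H]1C(C)(C)CC[C@@H]2O[Si](C)(C)C(C)(C)C | intermediate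
12 | lithium C7=C8 enolate of 11 | C[C@]12CC=C(O[Li])[C@@H](O[Si](CC)(CC)CC)[C@@H]1C(C)(C)CC[C@@H]2O[Si](C)(C)C(C)(C)C | intermediate (not isolated)
13 | 1α-(tert-butyldimethylsilyloxy)-6β-(triethylsilyloxy)-4,4,10-trimethyl-trans-decal-8-en-7-one | C[C@]12C=CC(=O)[C@@H](O[Si](CC)(CC)CC)[C@@H]1C(C)(C)CC[C@@H]2O[Si](C)(C)C(C)(C)C | intermediate
14 | formaldehyde | C=O | starting material
15 | 8-(hydroxymethyl) derivative of 13 | C[C@]12C=C(CO)C(=O)[C@@H](O[Si](CC)(CC)CC)[C@@H]1C(C)(C)CC[C@@H]2O[Si](C)(C)C(C)(C)C | intermediate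
16 | 8-(bromomethyl) derivative of 13 (ring A/B bromomethyl enone) | C[C@]12C=C(CBr)C(=O)[C@@H](O[Si](CC)(CC)CC)[C@@H]1C(C)(C)CC[C@@H]2O[Si](C)(C)C(C)(C)C | intermediate
17 | cyclopent-3-en-1-ol | OC1CC=CC1 | starting material
18 | cyclopentane-1,2,4-triol (1,2-cis, 4-OH trans) | O[C@H]1C[C@H](O)[C@H](O)C1 | intermediate
19 | cis-3,4-(isopropylidenedioxy)cyclopentan-1-ol (OH trans to the dioxolane) | O[C@H]1C[C@@H]2OC(C)(C)O[C@@H]2C1 | intermediate
20 | meso cis-3,4-(isopropylidenedioxy)cyclopentan-1-one | O=C1C[C@H]2OC(C)(C)O[C@H]2C1 | intermediate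
21 | lithium enolate of 20 on the side that becomes C13 | [Li]OC1=C[C@H]2OC(C)(C)O[C@H]2C1 | intermediate (not isolated)
22 | monoalkylated ketone (C13–C14 bond formed, ring C open) | O=C1C[C@@H]2OC(C)(C)O[C@@H]2[C@H]1CC3=C[C@]4(C)[C@@H](O[Si](C)(C)C(C)(C)C)CCC(C)(C)[C@H]4[C@H](O[Si](CC)(CC)CC)C3=O | intermediate (not isolated)
23 | C11 lithium enolate of 22 | [Li]OC1=C[C@@H]2OC(C)(C)O[C@@H]2[C@H]1CC3=C[C@]4(C)[C@@H](O[Si](C)(C)C(C)(C)C)CCC(C)(C)[C@H]4[C@H](O[Si](CC)(CC)CC)C3=O | intermediate (not isolated)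
24 | tetracyclic C7 lithium enolate | CC5(C)O[C@H]1[C@@H](O5)[C@@H]2[C@H]3C(=C(O[Li])[C@@H](O[Si](CC)(CC)CC)[C@@H]4C(C)(C)CC[C@H](O[Si](C)(C)C(C)(C)C)[C@@]34C)C[C@H]1C2=O | intermediate (not isolated)
25 | tetracyclic 12-ketone 7-(triethylsilyl) enol ether | CC5(C)O[C@H]1[C@@H](O5)[C@@H]2[C@H]3C(=C(O[Si](CC)(CC)CC)[C@@H](O[Si](CC)(CC)CC)[C@@H]4C(C)(C)CC[C@H](O[Si](C)(C)C(C)(C)C)[C@@]34C)C[C@H]1C2=O | intermediate
26 | tetracyclic 12-alcohol | CC5(C)O[C@H]1[C@@H](O5)[C@@H]2[C@H]3C(=C(O[Si](CC)(CC)CC)[C@@H](O[Si](CC)(CC)CC)[C@@H]4C(C)(C)CC[C@H](O[Si](C)(C)C(C)(C)C)[C@@]34C)C[C@H]1[C@@H]2O | intermediate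
27 | 12-O-(4-methoxybenzyl) ether of 26 | CC5(C)O[C@H]1[C@@H](O5)[C@@H]2[C@H]3C(=C(O[Si](CC)(CC)CC)[C@@H](O[Si](CC)(CC)CC)[C@@H]4C(C)(C)CC[C@H](O[Si](C)(C)C(C)(C)C)[C@@]34C)C[C@H]1[C@@H]2OCc6ccc(OC)cc6 | intermediate
28 | 12-O-PMB tetracyclic 8-en-7-one | CC5(C)O[C@H]1[C@@H](O5)[C@@H]2C3=C(C(=O)[C@@H](O[Si](CC)(CC)CC)[C@@H]4C(C)(C)CC[C@H](O[Si](C)(C)C(C)(C)C)[C@@]34C)C[C@H]1[C@@H]2OCc6ccc(OC)cc6 | intermediate
29 | potassium C6=C7 dienolate of 28 | CC5(C)O[C@H]1[C@@H](O5)[C@@H]2C3=C(C(O[K])=C(O[Si](CC)(CC)CC)[C@@H]4C(C)(C)CC[C@H](O[Si](C)(C)C(C)(C)C)[C@@]34C)C[C@H]1[C@@H]2OCc6ccc(OC)cc6 | intermediate (not isolated)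
30 | 6-(triethylsilyloxy)-6,8-dien-7-yl triflate | CC5(C)O[C@H]1[C@@H](O5)[C@@H]2C3=C(C(OS(=O)(=O)C(F)(F)F)=C(O[Si](CC)(CC)CC)[C@@H]4C(C)(C)CC[C@H](O[Si](C)(C)C(C)(C)C)[C@@]34C)C[C@H]1[C@@H]2OCc6ccc(OC)cc6 | intermediate
31 | 6-(triethylsilyloxy)-6,8-diene | CC5(C)O[C@H]1[C@@H](O5)[C@@H]2C3=C(C=C(O[Si](CC)(CC)CC)[C@@H]4C(C)(C)CC[C@H](O[Si](C)(C)C(C)(C)C)[C@@]34C)C[C@H]1[C@@H]2OCc6ccc(OC)cc6 | intermediate
32 | 8-en-6-one | CC5(C)O[C@H]1[C@@H](O5)[C@@H]2C3=C(CC(=O)[C@@H]4C(C)(C)CC[C@H](O[Si](C)(C)C(C)(C)C)[C@@]34C)C[C@H]1[C@@H]2OCc6ccc(OC)cc6 | intermediate (not isolated)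
33 | 8-en-6α-ol | CC5(C)O[C@H]1[C@@H](O5)[C@@H]2C3=C(C[C@H](O)[C@@H]4C(C)(C)CC[C@H](O[Si](C)(C)C(C)(C)C)[C@@]34C)C[C@H]1[C@@H]2OCc6ccc(OC)cc6 | intermediate
34 | 8-ene-1α,6α-diol | CC5(C)O[C@H]1[C@@H](O5)[C@@H]2C3=C(C[C@H](O)[C@@H]4C(C)(C)CC[C@H](O)[C@@]34C)C[C@H]1[C@@H]2OCc6ccc(OC)cc6 | intermediate
35 | 1α,6α-diacetate acetonide | CC5(C)O[C@H]1[C@@H](O5)[C@@H]2C3=C(C[C@H](OC(C)=O)[C@@H]4C(C)(C)CC[C@H](OC(C)=O)[C@@]34C)C[C@H]1[C@@H]2OCc6ccc(OC)cc6 | intermediate
36 | 15,16-diol 1α,6α-diacetate | O[C@H]1[C@@H](O)[C@@H]2C3=C(C[C@H](OC(C)=O)[C@@H]4C(C)(C)CC[C@H](OC(C)=O)[C@@]34C)C[C@H]1[C@@H]2OCc6ccc(OC)cc6 | intermediate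
37 | 15,16-dione 1α,6α-diacetate | O=C1C(=O)[C@@H]2C3=C(C[C@H](OC(C)=O)[C@@H]4C(C)(C)CC[C@H](OC(C)=O)[C@@]34C)C[C@H]1[C@@H]2OCc6ccc(OC)cc6 | intermediate
38 | 12-O-(4-methoxybenzyl)-1α,6α-diacetoxyjungermannenone C | C=C1C(=O)[C@@H]2C3=C(C[C@H](OC(C)=O)[C@@H]4C(C)(C)CC[C@H](OC(C)=O)[C@@]34C)C[C@H]1[C@@H]2OCc6ccc(OC)cc6 | intermediate
39 | 1α,6α-diacetoxyjungermannenone C | C=C1C(=O)[C@@H]2C3=C(C[C@H](OC(C)=O)[C@@H]4C(C)(C)CC[C@H](OC(C)=O)[C@@]34C)C[C@H]1[C@@H]2O | target

**Count and risks**
Total steps: 25. Longest linear sequence: 22 steps (steps 1–9 and 13–25); steps 10–12 form the short branch.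

The three steps most likely to fail:

Step 13. The cyclopentanone enolates carry a β-oxygen, so opening of the dioxolane by β-elimination may outrun ring closure at the hindered C9, and selection between the enantiotopic α-carbons may be incomplete. The fallback splits the annulation and closes the ring without a free enolate. It sets out from 20 and 16, which are joined as in the first half of step 13, and the monoalkylated ketone 22 is isolated. Kinetic deprotonation with LiN(iPr)2 in the presence of Et3SiCl at −78 °C (in situ quench) gives the C11 triethylsilyl enol ether F1. A silyl-transfer intramolecular Mukaiyama–Michael reaction (Tf2NH cat., CH2Cl2, −78 °C) then forms C9–C11 and moves the silyl group to the C7 oxygen, so the route is rejoined at 25.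

Step 17. Deprotonation of the tertiary, oxygen-bearing C6–H may be too slow in the pocket under the C4 and C10 methyls, or allylic strain in the tetrasubstituted enol may block O-sulfonylation. The fallback removes the C7 oxygen by radical deoxygenation and makes the C6 ketone by oxidation. It sets out from 28: Luche reduction (NaBH4, CeCl3, MeOH) gives the 7-hydroxy-8-ene F2, and NaH, CS2 and MeI give the S-methyl xanthate F3. Barton–McCombie reduction (Bu3SnH, AIBN, toluene, 80 °C) should deliver hydrogen to the less hindered C7 end of the allyl radical and give the 7-deoxy-8-ene 6β-triethylsilyl ether F4. Selective removal of the triethylsilyl group (HF·pyridine, pyridine, 0 °C) gives the 8-en-6β-ol F5, and Dess–Martin oxidation gives ketone 32, which is reduced as in step 19; the route is rejoined at 33.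

Step 24. The ylide may not distinguish the C15 and C16 carbonyls well enough, or may methylenate twice. The fallback fixes the position of the methylene by enolisation instead. It sets out from 36: pivaloyl chloride in pyridine at 0 °C acylates the less hindered C16 hydroxyl to the 16-pivalate F6 (a regioisomeric pivalate can be separated here and recycled by hydrolysis). Dess–Martin oxidation gives the 15-ketone 16-pivalate F7, and SmI2 (THF/MeOH, −78 °C) removes the α-acyloxy group to give the 16-deoxy 15-ketone F8. This ketone can enolise only toward C16, because C11 is a bridgehead. α-Methylenation with paraformaldehyde and N-methylanilinium trifluoroacetate (THF, 65 °C) then gives the α-methylene ketone, and the route is rejoined at 38.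

Further compounds
F1 | step 13 | C11 triethylsilyl enol ether of monoalkylated ketone 22 | CC[Si](CC)(CC)OC1=C[C@@H]2OC(C)(C)O[C@@H]2[C@H]1CC3=C[C@]4(C)[C@@H](O[Si](C)(C)C(C)(C)C)CCC(C)(C)[C@H]4[C@H](O[Si](CC)(CC)CC)C3=O
F2 | step 17 | 7α-hydroxy-8-ene (allylic alcohol from 28) | CC5(C)O[C@H]1[C@@H](O5)[C@@H]2C3=C([C@H](O)[C@@H](O[Si](CC)(CC)CC)[C@@H]4C(C)(C)CC[C@H](O[Si](C)(C)C(C)(C)C)[C@@]34C)C[C@H]1[C@@H]2OCc6ccc(OC)cc6
F3 | step 17 | S-methyl xanthate of F2 | CC5(C)O[C@H]1[C@@H](O5)[C@@H]2C3=C([C@H](OC(=S)SC)[C@@H](O[Si](CC)(CC)CC)[C@@H]4C(C)(C)CC[C@H](O[Si](C)(C)C(C)(C)C)[C@@]34C)C[C@H]1[C@@H]2OCc6ccc(OC)cc6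
F4 | step 17 | 7-deoxy-8-ene 6β-triethylsilyl ether | CC5(C)O[C@H]1[C@@H](O5)[C@@H]2C3=C(C[C@@H](O[Si](CC)(CC)CC)[C@@H]4C(C)(C)CC[C@H](O[Si](C)(C)C(C)(C)C)[C@@]34C)C[C@H]1[C@@H]2OCc6ccc(OC)cc6
F5 | step 17 | 7-deoxy-8-en-6β-ol | CC5(C)O[C@H]1[C@@H](O5)[C@@H]2C3=C(C[C@@H](O)[C@@H]4C(C)(C)CC[C@H](O[Si](C)(C)C(C)(C)C)[C@@]34C)C[C@H]1[C@@H]2OCc6ccc(OC)cc6
F6 | step 24 | 16-pivalate of diol 36 | CC(C)(C)C(=O)O[C@H]1[C@@H](O)[C@@H]2C3=C(C[C@H](OC(C)=O)[C@@H]4C(C)(C)CC[C@H](OC(C)=O)[C@@]34C)C[C@H]1[C@@H]2OCc6ccc(OC)cc6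
F7 | step 24 | 15-ketone 16-pivalate | CC(C)(C)C(=O)O[C@H]1C(=O)[C@@H]2C3=C(C[C@H](OC(C)=O)[C@@H]4C(C)(C)CC[C@H](OC(C)=O)[C@@]34C)C[C@H]1[C@@H]2OCc6ccc(OC)cc6
F8 | step 24 | 16-deoxy 15-ketone | C1C(=O)[C@@H]2C3=C(C[C@H](OC(C)=O)[C@@H]4C(C)(C)CC[C@H](OC(C)=O)[C@@]34C)C[C@H]1[C@@H]2OCc6ccc(OC)cc6
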